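(Readings and results come from a simulation for an exercise; noise was put on by code.)

If little Q is at hand and a flask must stand for 2.5 d, reckon what it keeps of X from runs that stopped at 30.0 h.

| setting | delta | beta | zeta | summer | winter | autumn | dusk |
|---|---|---|---|---|---|---|---|
| Q | 0.014 M | 0.032 M | 0.12 M | 0.012 M | 0.025 M | 0.050 M | 0.10 M |
| D | 0.10 M | 0.10 M | 0.10 M | 0.100 M | 0.100 M | 0.100 M | 0.100 M |
| remark | run made earlier | run made earlier | run made earlier |  |  |  |  |
| time |  |  |  | 2.5 d | 2.5 d | 2.5 d | 2.5 d |

| run | time / h | X / % | Q / % |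
|---|---|---|---|
| delta | 2.50 | 70.4 | 20.7 |
| delta | 8.00 | 65.2 | 7.0 |
| delta | 15.0 | 47.0 | 3.8 |
| delta | 20.0 | 39.7 | 5.6 |
| delta | 30.0 | 26.2 | 4.0 |
| beta | 2.50 | 67.1 | 25.6 |
| beta | 8.00 | 64.8 | 11.4 |
| beta | 15.0 | 49.4 | 8.4 |
| beta | 20.0 | 41.3 | 6.5 |
| beta | 30.0 | 30.0 | 5.0 |
| zeta | 2.50 | 49.3 | 38.8 |
| zeta | 8.00 | 44.5 | 21.5 |
| zeta | 15.0 | 33.5 | 17.1 |
| zeta | 20.0 | 28.8 | 15.3 |
| zeta | 30.0 | 20.8 | 11.2 |

(readings scatter by 1 percentage point)

- a species is counted by the Q in it: one J counts as two
- reactions considered so far: Q + D <-> X; Q + X -> J; X <-> G; D + X -> L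
- "hardly changes" means that all values lie within two and a half points (for a concentration: within two and a half percent of the largest)

1. amount of X at the end, in percent of the Q charged for summer, winter, autumn, dusk, in this order
2. how the row runs (falls, then rises / rises, then falls / falls all the way / rises all the way / hardly changes)

From 8.00 h on, X only falls in every run, so take the drain constant, the fall of ln X per hour in delta between 8.00 h and 30.0 h: 0.0414 h⁻¹. It serves as a pseudo-first-order constant, and delta is the run nearest to summer in charge.

Bracket summer from below by holding this constant from 30.0 h to the end. The reading 26.2% then shrinks to 7.56%. The drain slows as D is used, so a held constant is the fast case.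

Bracket summer from above by letting the constant scale with cD, with D at its lowest possible share. Each Q can tie up at most 2 D, as in L, so the share left is 76.0% of the charge. Apply that share over the whole stretch and X ends at 10.2%.

For the row, beta's reading at the last time stands higher than delta's or zeta's. Beta's drain constant, 0.0350 h⁻¹, is also lower than delta's. So expect a row that rises, then falls.

The forecast gives 9%, 14%, 15% and 12.5%, rises, then falls, with the words "At low Q, D stays high, so X keeps draining", and its summer point lies inside the bracket.

The flasks give 7.38%, 11.2%, 16.4% and 13.2%: rises, then falls.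

    Q + D ⇌ X (K = 111 L mol⁻¹, k = 7.47 L mol⁻¹ h⁻¹)
    Q + X → J (k = 0.944 L mol⁻¹ h⁻¹)
    X ⇌ G (K = 0.489, k = 0.00177 h⁻¹)
    D + X → L (k = 0.553 L mol⁻¹ h⁻¹)

Summer ends 0.18 percentage points under the lower edge, and the reading behind that edge carries 1 point. In summer, D stands at 78.0% of its charge at 2.50 d, above the floor of 76.0%. Now use the drain constant on winter, with beta as its neighbour: held from 30.0%, it gives 10.5%, and winter ends at 11.2%.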